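## Structural features

The target is a linear tridepside of three benzene rings (A, B and C), each an orsellinic-acid-type unit in which C1 carries a carbonyl carbon, C2 and C4 carry oxygen and C6 carries a methyl group. Two aryl ester bonds hold the chain together, one from the ring A carbonyl to O4 of ring B and one from the ring B carbonyl to O4 of ring C. There is no stereocentre, so the problem is one of regiochemistry and of telling six oxygen functions apart: ring A keeps two free phenols, ring B keeps one C2 phenol hydrogen-bonded to its ester carbonyl, and ring C has a methyl ether on C2 and a free carboxylic acid on C1. Every carbonyl sits between two ortho substituents, so each acyl transfer is hindered, yet the aryl esters remain sensitive to hydroxide, alkoxides and amines. Electron-rich ortho-oxygenated benzoic acids also lose CO2 in hot acid, so the last operation should be neutral. The real difficulty is ring C, where O2 must be methylated while O4 stays available for acylation, the reverse of the innate reactivity of an orsellinate. The key step exploits the fact that in ring C the carboxyl-bearing C1 and the methyl-bearing C6 are neighbours and C1 is flanked on its other side by the C2 methoxy group, so that a C1–C6 aryne next to that methoxy group can accept methyl at C6 and CO2 at C1 in one operation. The O2/O4 differentiation is thereby settled on a phloroglucinol ether before any carboxyl group exists.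

## Logic of the disconnections

22 to 21. The four O–CH2Ph bonds are cut (three phenolic ethers on rings A and B, one ester on the ring C carboxyl). One neutral hydrogenolysis then releases every acidic group at the end without exposing the aryl esters to acid or base. The demand is that 21 carries nothing else that is reducible and that all masked functions wear the same group.

21 to 19 and 12 (through 20). The ester bond between the ring B carbonyl and O4 of ring C is cut. This is the convergent cut, giving two halves of similar size. The phenol of 12 is the only nucleophile present and is unhindered. The forward step must activate the doubly ortho-substituted acid 19 as 20 without disturbing its internal aryl ester, and must use a non-nucleophilic base.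

12 to 11 to 10. The O4–Si bond and the carboxyl O–CH2Ph bond are cut. A silyl ether on O4 is orthogonal to benzyl, so the ring C carboxyl can be a benzyl ester. This removes the need for a separate acid-labile ester and a final acid treatment. The esterification must use a base too weak to cleave the aryl silyl ether, and the desilylation must be buffered.

10 to 4, 5 and 6 (key disconnection). The C6–CH3 and C1–CO2H bonds of ring C are cut, with no ring opened. Ring C falls back to 4, in which the three oxygens are already differentiated. In 4 iodine sits on the future C1, the sulfonate on the future C6, the methoxy group on the future C2 and the silyloxy group, para to iodine, on the future C4, which is exactly what 10 requires. The forward step needs complete halogen–metal exchange before the aryne exists, an excess of 5, and regiocontrol by the methoxy group.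

4 to 3 to 2 to 1. The O–S bond, the C–I bond and the O–Si bond are cut. The methoxy group is bought with 1, so only one symmetric diol has to be desymmetrized. The bulky silyl group on the future O4 does three jobs: it protects, it screens both neighbouring ring positions so that iodine is steered between OH and OMe, and it is orthogonal to benzyl. A benzyl ether at this position would lose the second and third advantages. The demand is a mono-silylation with recycling of material and a position-selective iodination.

19 to 18 to 17. The carboxyl C–O bond is cut by lowering the oxidation level to the aldehyde, and the O2–CH2Ph bond of ring B is cut. An aldehyde cannot be activated as an acylating agent, so C1 of ring B stays inert while the A–B ester is made. The forward steps need a chlorite oxidation that tolerates the ester and an alkylation of a chelated phenol under mild base.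

17 to 15 and 13 (through 16). The ester bond between the ring A carbonyl and O4 of ring B is cut. In 13 the C2 hydroxyl is tied up by the formyl group, so the C4 hydroxyl alone is acylated and ring B needs no protecting group at this stage. The demand is regioselective acylation with one equivalent of 16.

15 to 14 to 13. The carboxyl C–O bond (oxidation level) and two O–CH2Ph bonds are cut. Rings A and B then come from the same commercial aldehyde. Both forward steps are routine.

## Other disconnections considered

Alternative 1: The cut opens ring C along C1–C2 and C5–C6. In the forward direction the four-carbon ketene acetal diene 1,1-dimethoxy-3-(trimethylsilyloxy)buta-1,3-diene A1 would add to benzyl but-2-ynoate A2 in a Diels–Alder reaction. The adduct would aromatize by elimination of one methoxy group and loss of the silyl group to benzyl 4-hydroxy-2-methoxy-6-methylbenzoate A3. The product A3 is the same compound as 12.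
- In favour: the polarity of both partners fixes the regiochemistry, since the nucleophilic CH2 terminus of A1 bonds to the methyl-bearing carbon of A2. In A3 the methoxy group, the free O4 phenol and the benzyl ester arrive in final form and no protecting group is moved.
- Against: A2 is a β-alkyl alkynoate and a sluggish dienophile, so the heating it would need competes with decomposition and hydrolysis of A1. A1 must be prepared and used fresh.
- Structure: the two plans are equal, because A3 and 12 are one compound and both plans deliver the O2 methyl ether with O4 free.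
- Mechanism: the aryne route is a low-temperature ionic addition whose regiochemistry is enforced by a substituent directly beside the reacting bond. The cycloaddition to A3 depends on a labile diene meeting an unreactive alkyne.
- Step economy: Alternative 1 is the better plan. It would reach A3 in one step from A1 and A2, plus the preparation of A1, where the chosen route needs six steps to 12.

Alternative 2: The cut takes ring B apart on a preformed ester of ring C, at C1–C2, C2–C3, C4–C5 and C5–C6 of ring B. Irradiation of the diazo ketone benzyl 4-{[(2E)-5-diazo-3-methyl-4-oxopent-2-enoyl]oxy}-2-methoxy-6-methylbenzoate A4 would trigger a Wolff rearrangement to the corresponding vinyl-substituted ketene. (2+2) addition of that ketene to (triisopropylsilyloxy)acetylene A5, four-electron ring opening, six-electron electrocyclization and tautomerization would then give benzyl 4-{[2-hydroxy-6-methyl-4-(triisopropylsilyloxy)benzoyl]oxy}-2-methoxy-6-methylbenzoate A6.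
- In favour: the two oxygens of ring B in A6 are differentiated by mechanism, the ketene oxygen becoming the free C2 phenol and the alkyne oxygen the O4 silyl ether. The hindered B–C ester is made while its acyl carbon is still an unhindered unsaturated acid.
- Against: A4 requires a differentiated methyl-substituted butenedioic acid unit attached to 12 and a diazo-transfer step. The photolysis would be run on an aryl ester that can undergo photo-Fries rearrangement. A5 is a sensitive reagent. From A6, desilylation, acylation of O4 with 16 and hydrogenolysis still follow.
- Structure: Alternative 2 is the better plan for ring B. A6 needs no counterpart of step 10, and no chelated phenol is alkylated in the presence of an aryl ester. It is equal for ring C, since 12 must still be made.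
- Mechanism: the pericyclic cascade to A6 is regiochemically secure, but it rests on diazo compounds and photochemistry where the chosen route uses acylations and chlorite oxidations.
- Step economy: no gain. Preparing A4 and A5, the benzannulation to A6, the desilylation and the acylation by 16 would be no shorter than steps 7 to 12.

Alternative 3: The cut opens ring B at C3–C4 and C1–C6. The bis-silyl dienol ether benzyl 4-{[1,3-bis(trimethylsilyloxy)buta-1,3-dien-1-yl]oxy}-2-methoxy-6-methylbenzoate A7, obtained by acetoacetylation of 12 and double silylation, would react with 4,4-bis(allyloxy)but-3-en-2-one A8 under TiCl4. The terminal diene carbon would attack the acetal carbon and the central diene carbon would close onto the ketone. Dehydration and loss of one allyloxy group would then give benzyl 4-{[4-(allyloxy)-2-hydroxy-6-methylbenzoyl]oxy}-2-methoxy-6-methylbenzoate A9.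
- In favour: the chemistry is ionic, without photochemistry or diazo compounds. In A9 ring B arrives with the C2 phenol free and an allyl ether on O4 that is orthogonal to benzyl. The B–C ester is made by simple acetoacetylation.
- Against: TiCl4 would meet the benzyl ester and the ortho-methoxy benzoate of ring C, so chelation and cleavage are possible. An aryl acetoacetate can expel the aryloxide on enolization (acylketene formation), so making A7 is delicate. If the carbonyl of A8 were attacked first, the regioisomer of A9 would form. A8 must be prepared, and from A9 deallylation, acylation with 16 and hydrogenolysis follow.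
- Structure: A9 is equal to A6 and better than the chosen plan for the oxygen pattern of ring B. The plans are equal for ring C.
- Mechanism: the route to A9 is less secure than the chosen acylation sequence, because of the strong Lewis acid on a polyfunctional aryl ester.
- Step economy: about equal to the chosen route for the A–B half, with no clear saving.

Key step: step 4

Assumption: 5-methoxyresorcinol and 2,4-dihydroxy-6-methylbenzaldehyde are taken as catalogue chemicals; in every ring C1 is the carbon that bears the carbonyl carbon, C2 and C4 bear oxygen and C6 bears methyl.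
Remark: building blocks that supply carbon atoms of the target skeleton are numbered as reactants; donors of protecting groups, halogen or oxygen are listed with SMILES in each step.

Step 1
Reactants: 1 5-methoxyresorcinol
Product: 2 3-methoxy-5-[(triisopropylsilyl)oxy]phenol
Conditions: iPr3SiCl (0.95 equiv), imidazole, DMF, 0 °C to rt
Reagents that add atoms: triisopropylsilyl chloride, CC(C)[Si](Cl)(C(C)C)C(C)C
Why: Imidazole-promoted O-silylation of a phenol; with slightly less than one equivalent of the bulky chloride the mono-ether should predominate and should separate easily from unchanged 1, which is recycled.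

Step 2
Reactants: 2 3-methoxy-5-[(triisopropylsilyl)oxy]phenol
Product: 3 2-iodo-3-methoxy-5-[(triisopropylsilyl)oxy]phenol
Conditions: N-iodosuccinimide (1.0 equiv), CH2Cl2, -40 to 0 °C, dark
Reagents that add atoms: N-iodosuccinimide, O=C1CCC(=O)N1I
Why: Electrophilic aromatic iodination of an activated phenol; every ring CH is ortho or para to all three oxygens, but the two positions next to the OSi(iPr)3 group are screened by it, so iodine should enter C2, ortho to the free hydroxyl and between OH and OMe.

Step 3
Reactants: 3 2-iodo-3-methoxy-5-[(triisopropylsilyl)oxy]phenol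
Product: 4 2-iodo-3-methoxy-5-[(triisopropylsilyl)oxy]phenyl 4-chlorobenzenesulfonate
Conditions: 4-ClC6H4SO2Cl, Et3N, DMAP (cat.), CH2Cl2, 0 °C to rt
Reagents that add atoms: 4-chlorobenzenesulfonyl chloride, O=S(=O)(Cl)c1ccc(Cl)cc1
Why: O-Sulfonylation of the phenol; the 4-chlorobenzenesulfonate is inert to the exchange reagent at -78 °C and is expelled from the ortho-magnesiated arene on warming, which is what an aryne precursor of this type requires.

Step 4
Reactants: 4 2-iodo-3-methoxy-5-[(triisopropylsilyl)oxy]phenyl 4-chlorobenzenesulfonate; 5 methylmagnesium chloride; 6 carbon dioxide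
Product: 10 2-methoxy-6-methyl-4-[(triisopropylsilyl)oxy]benzoic acid, via magnesiated sulfonate 7 (not isolated), via aryne 8 (not isolated), via arylmagnesium chloride 9 (not isolated)
Conditions: iPrMgCl (1.05 equiv), THF, -78 °C; MeMgCl (4 equiv), -78 °C to rt; CO2 (gas), -20 °C to rt; cold aq. HCl to pH 3
Reagents that add atoms: none
Why: Iodine-magnesium exchange at the iodinated carbon (future C1) is faster at -78 °C than any attack on the sulfonate and gives 7, which is stable in the cold. On warming, 4-chlorobenzenesulfonate leaves from the neighbouring carbon (future C6) and the aryne 8 forms in the presence of an excess of 5. The methyl group adds to C6, the aryne carbon remote from the methoxy group, because the inductively withdrawing C2-O bond stabilizes carbanion character at C1, distorts the aryne so that C6 is the more electrophilic end, and lets the methoxy oxygen coordinate the magnesium arriving at C1; this gives 9. The hindered but strongly nucleophilic arylmagnesium 9 then adds to 6 and acidification releases 10, so the C6-CH3 and C1-CO2H bonds are made in one flask. The closest known reaction type is aryne generation from 2-iodoaryl arenesulfonates by halogen-magnesium exchange, followed by carbomagnesiation of the aryne and electrophilic trapping of the new arylmagnesium. No ring is closed and no stereocentre is formed. The selectivity needed is regiochemical and is secured by the C2 methoxy group directly beside the triple bond, the C4 silyloxy group being one carbon further away and exerting only a weaker bias; chemoselectivity comes from completing the exchange before the aryne exists, from the excess of 5 over 7 and 9, and from the inertness of the aryl silyl ether to Grignard reagents.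

Step 5
Reactants: 10 2-methoxy-6-methyl-4-[(triisopropylsilyl)oxy]benzoic acid
Product: 11 benzyl 2-methoxy-6-methyl-4-[(triisopropylsilyl)oxy]benzoate
Conditions: BnBr, KHCO3, DMF, rt to 40 °C
Reagents that add atoms: benzyl bromide, BrCc1ccccc1
Why: SN2 O-alkylation of the carboxylate; KHCO3 ionizes only the acid, so the aryl silyl ether is not cleaved, and the hindered carboxyl reacts at its remote oxygen.

Step 6
Reactants: 11 benzyl 2-methoxy-6-methyl-4-[(triisopropylsilyl)oxy]benzoate
Product: 12 benzyl 4-hydroxy-2-methoxy-6-methylbenzoate
Conditions: Bu4NF, AcOH, THF, 0 °C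
Reagents that add atoms: none
Why: Fluoride-induced cleavage of the aryl silyl ether, driven by Si-F bond formation; acetic acid buffers the phenoxide so the benzyl ester is not touched.

Step 7
Reactants: 13 2,4-dihydroxy-6-methylbenzaldehyde
Product: 14 2,4-bis(benzyloxy)-6-methylbenzaldehyde
Conditions: BnBr (2.5 equiv), K2CO3, DMF, 60 °C
Reagents that add atoms: benzyl bromide, BrCc1ccccc1
Why: Williamson etherification of both phenols; the hydrogen-bonded C2 hydroxyl needs the excess reagent and warming.

Step 8
Reactants: 14 2,4-bis(benzyloxy)-6-methylbenzaldehyde
Product: 15 2,4-bis(benzyloxy)-6-methylbenzoic acid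
Conditions: NaClO2, NaH2PO4, 2-methyl-2-butene, t-BuOH/THF/H2O, rt
Reagents that add atoms: sodium chlorite, [Na+].[O-]Cl=O
Why: Pinnick oxidation of the aldehyde to the acid; 2-methyl-2-butene removes hypochlorous acid and so protects the electron-rich ring from chlorination, and benzyl ethers are inert.

Step 9
Reactants: 15 2,4-bis(benzyloxy)-6-methylbenzoic acid; 13 2,4-dihydroxy-6-methylbenzaldehyde
Product: 17 4-formyl-3-hydroxy-5-methylphenyl 2,4-bis(benzyloxy)-6-methylbenzoate, via acid chloride 16 (not isolated)
Conditions: (COCl)2, DMF (cat.), CH2Cl2, 0 °C to rt, evaporate; then 13 (1.0 equiv), Et3N, CH2Cl2, 0 °C to rt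
Reagents that add atoms: none
Why: Acid chloride formation followed by base-mediated O-acylation of a phenol; in 13 the C2 hydroxyl is locked in a hydrogen bond to the formyl group, so the more acidic, unhindered C4 hydroxyl is the one acylated and ring B needs no prior protection.

Step 10
Reactants: 17 4-formyl-3-hydroxy-5-methylphenyl 2,4-bis(benzyloxy)-6-methylbenzoate
Product: 18 3-(benzyloxy)-4-formyl-5-methylphenyl 2,4-bis(benzyloxy)-6-methylbenzoate
Conditions: BnBr, K2CO3 (anhydrous), DMF, rt to 40 °C
Reagents that add atoms: benzyl bromide, BrCc1ccccc1
Why: Williamson etherification of the chelated phenol; the aryl ester is flanked by two ortho substituents on its acyl side and should resist anhydrous carbonate and the weakly nucleophilic phenoxide.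

Step 11
Reactants: 18 3-(benzyloxy)-4-formyl-5-methylphenyl 2,4-bis(benzyloxy)-6-methylbenzoate
Product: 19 2-(benzyloxy)-4-{[2,4-bis(benzyloxy)-6-methylbenzoyl]oxy}-6-methylbenzoic acid
Conditions: NaClO2, NaH2PO4, 2-methyl-2-butene, t-BuOH/THF/H2O, rt
Reagents that add atoms: sodium chlorite, [Na+].[O-]Cl=O
Why: Pinnick oxidation at buffered, weakly acidic pH, which leaves the aryl ester and the benzyl ethers untouched.

Step 12
Reactants: 19 2-(benzyloxy)-4-{[2,4-bis(benzyloxy)-6-methylbenzoyl]oxy}-6-methylbenzoic acid; 12 benzyl 4-hydroxy-2-methoxy-6-methylbenzoate
Product: 21 benzyl 4-{[2-(benzyloxy)-4-{[2,4-bis(benzyloxy)-6-methylbenzoyl]oxy}-6-methylbenzoyl]oxy}-2-methoxy-6-methylbenzoate, via didepside acid chloride 20 (not isolated)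
Conditions: (COCl)2, DMF (cat.), CH2Cl2, 0 °C to rt, evaporate; then 12, Et3N, DMAP (cat.), CH2Cl2, 0 °C to rt
Reagents that add atoms: none
Why: DMAP-catalysed acylation (acylpyridinium) of the unhindered phenol of 12 by the acid chloride; Et3N is non-nucleophilic, so neither aryl ester should be transesterified.

Step 13
Reactants: 21 benzyl 4-{[2-(benzyloxy)-4-{[2,4-bis(benzyloxy)-6-methylbenzoyl]oxy}-6-methylbenzoyl]oxy}-2-methoxy-6-methylbenzoate
Product: 22 4-({4-[(2,4-dihydroxy-6-methylbenzoyl)oxy]-2-hydroxy-6-methylbenzoyl}oxy)-2-methoxy-6-methylbenzoic acid (CNP0283563.0)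
Conditions: H2 (1 atm), Pd/C, EtOAc/THF, rt
Reagents that add atoms: none
Why: Catalytic hydrogenolysis of three benzyl ethers and the benzyl ester; aryl esters, the methyl ether and the arenes are inert under these conditions, so all four acidic groups are released in one neutral operation.

Compound list

1 | 5-methoxyresorcinol (5-methoxybenzene-1,3-diol) | COc1cc(O)cc(O)c1 | starting material
2 | 3-methoxy-5-[(triisopropylsilyl)oxy]phenol | COc1cc(O)cc(O[Si](C(C)C)(C(C)C)C(C)C)c1 | intermediate
3 | 2-iodo-3-methoxy-5-[(triisopropylsilyl)oxy]phenol | COc1cc(O[Si](C(C)C)(C(C)C)C(C)C)cc(O)c1I | intermediate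
4 | 2-iodo-3-methoxy-5-[(triisopropylsilyl)oxy]phenyl 4-chlorobenzenesulfonate | COc1cc(O[Si](C(C)C)(C(C)C)C(C)C)cc(OS(=O)(=O)c2ccc(Cl)cc2)c1I | intermediate
5 | methylmagnesium chloride | C[Mg]Cl | starting material
6 | carbon dioxide | O=C=O | starting material
7 | chloro{2-[(4-chlorophenyl)sulfonyloxy]-6-methoxy-4-[(triisopropylsilyl)oxy]phenyl}magnesium (magnesiated sulfonate) | COc1cc(O[Si](C(C)C)(C(C)C)C(C)C)cc(OS(=O)(=O)c2ccc(Cl)cc2)c1[Mg]Cl | intermediate
8 | 3-methoxy-5-[(triisopropylsilyl)oxy]benzyne (aryne across the future C1 and C6) | COC1=CC(O[Si](C(C)C)(C(C)C)C(C)C)=CC#C1 | intermediate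
9 | chloro{2-methoxy-6-methyl-4-[(triisopropylsilyl)oxy]phenyl}magnesium (arylmagnesium chloride) | COc1cc(O[Si](C(C)C)(C(C)C)C(C)C)cc(C)c1[Mg]Cl | intermediate
10 | 2-methoxy-6-methyl-4-[(triisopropylsilyl)oxy]benzoic acid | COc1cc(O[Si](C(C)C)(C(C)C)C(C)C)cc(C)c1C(=O)O | intermediate
11 | benzyl 2-methoxy-6-methyl-4-[(triisopropylsilyl)oxy]benzoate | COc1cc(O[Si](C(C)C)(C(C)C)C(C)C)cc(C)c1C(=O)OCc1ccccc1 | intermediate
12 | benzyl 4-hydroxy-2-methoxy-6-methylbenzoate | COc1cc(O)cc(C)c1C(=O)OCc1ccccc1 | intermediate
13 | 2,4-dihydroxy-6-methylbenzaldehyde | Cc1cc(O)cc(O)c1C=O | starting material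
14 | 2,4-bis(benzyloxy)-6-methylbenzaldehyde | Cc1cc(OCc2ccccc2)cc(OCc2ccccc2)c1C=O | intermediate
15 | 2,4-bis(benzyloxy)-6-methylbenzoic acid | Cc1cc(OCc2ccccc2)cc(OCc2ccccc2)c1C(=O)O | intermediate
16 | 2,4-bis(benzyloxy)-6-methylbenzoyl chloride | Cc1cc(OCc2ccccc2)cc(OCc2ccccc2)c1C(=O)Cl | intermediate
17 | 4-formyl-3-hydroxy-5-methylphenyl 2,4-bis(benzyloxy)-6-methylbenzoate | Cc1cc(OCc2ccccc2)cc(OCc2ccccc2)c1C(=O)Oc1cc(C)c(C=O)c(O)c1 | intermediate
18 | 3-(benzyloxy)-4-formyl-5-methylphenyl 2,4-bis(benzyloxy)-6-methylbenzoate | Cc1cc(OCc2ccccc2)cc(OCc2ccccc2)c1C(=O)Oc1cc(C)c(C=O)c(OCc2ccccc2)c1 | intermediate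
19 | 2-(benzyloxy)-4-{[2,4-bis(benzyloxy)-6-methylbenzoyl]oxy}-6-methylbenzoic acid | Cc1cc(OCc2ccccc2)cc(OCc2ccccc2)c1C(=O)Oc1cc(C)c(C(=O)O)c(OCc2ccccc2)c1 | intermediate
20 | 2-(benzyloxy)-4-{[2,4-bis(benzyloxy)-6-methylbenzoyl]oxy}-6-methylbenzoyl chloride | Cc1cc(OCc2ccccc2)cc(OCc2ccccc2)c1C(=O)Oc1cc(C)c(C(=O)Cl)c(OCc2ccccc2)c1 | intermediate
21 | benzyl 4-{[2-(benzyloxy)-4-{[2,4-bis(benzyloxy)-6-methylbenzoyl]oxy}-6-methylbenzoyl]oxy}-2-methoxy-6-methylbenzoate | COc1cc(OC(=O)c2c(C)cc(OC(=O)c3c(C)cc(OCc4ccccc4)cc3OCc3ccccc3)cc2OCc2ccccc2)cc(C)c1C(=O)OCc1ccccc1 | intermediate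
22 | 4-({4-[(2,4-dihydroxy-6-methylbenzoyl)oxy]-2-hydroxy-6-methylbenzoyl}oxy)-2-methoxy-6-methylbenzoic acid | COc1cc(OC(=O)c2c(C)cc(OC(=O)c3c(C)cc(O)cc3O)cc2O)cc(C)c1C(=O)O | target

Total step count: 13. Longest linear sequence: 8 steps (steps 1 to 6, then 12 and 13). The A–B branch (steps 7 to 11, then 12 and 13) is 7 steps.

Steps least certain to work

Step 4 (key step). The most likely failure is unproductive consumption of the aryne: addition of the arylmagnesium species 7 or 9, or of isopropyl-derived nucleophiles, in competition with 5, or protonation of 9 before carboxylation. Loss of regiocontrol is less likely. The fallback makes the same two bonds without an aryne, sets out from 3 and comes back at 11. Palladium-catalysed benzyloxycarbonylation of the aryl iodide of 3 (Pd(OAc)2, Xantphos, CO, BnOH, Et3N) would give benzyl 2-hydroxy-6-methoxy-4-[(triisopropylsilyl)oxy]benzoate F1. Triflation of its phenol (Tf2O, pyridine, CH2Cl2) would give benzyl 2-methoxy-4-[(triisopropylsilyl)oxy]-6-{[(trifluoromethyl)sulfonyl]oxy}benzoate F2. A Negishi coupling with MeZnCl (PdCl2(dppf), THF, 60 °C) would then place the methyl group on C6 and deliver 11.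

Step 2. The most likely failure is poor positional selectivity of the iodination (attack next to the silyloxy group) or over-iodination, because all three ring positions are electronically activated. The fallback replaces electrophilic substitution by directed ortho-metalation, sets out from 2 and comes back at 3. Protection of the phenol (MeOCH2Cl, iPr2NEt) would give 1-methoxy-3-(methoxymethoxy)-5-[(triisopropylsilyl)oxy]benzene F3. Lithiation with n-BuLi in THF at 0 °C, which can only occur between the two coordinating ether oxygens and not beside the bulky silyl ether, followed by I2, would give 2-iodo-1-methoxy-3-(methoxymethoxy)-5-[(triisopropylsilyl)oxy]benzene F4. Mild acid methanolysis (HCl, MeOH, rt) would remove the acetal and give 3.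

Step 10. The most likely failure is cleavage or transfer of the aryl ester under the basic alkylation, or incomplete alkylation of the chelated phenol. The fallback installs the benzyl ether before the ester exists, sets out from 13 and comes back at 18. Selective O4 allylation of 13 (allyl bromide, KHCO3, MeCN) would give 4-(allyloxy)-2-hydroxy-6-methylbenzaldehyde F5. Benzylation (BnBr, K2CO3, DMF) would give 4-(allyloxy)-2-(benzyloxy)-6-methylbenzaldehyde F6. Allyl transfer to 4-MeC6H4SO2Na catalysed by Pd(PPh3)4, a zerovalent palladium complex, would free 2-(benzyloxy)-4-hydroxy-6-methylbenzaldehyde F7. Acylation of F7 with 16 under the conditions of step 9 would give 18.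

Step 12. The most likely failure is slow acyl transfer from the large, doubly ortho-substituted acid chloride, which would allow hydrolysis or acyl scrambling at the internal ester during activation. The fallback assembles the chain linearly so that no activated acid contains an ester. It sets out from 12, takes its ring B unit from 13 through F6 of the step 10 fallback, and comes back at 21. Pinnick oxidation of F6 would give 4-(allyloxy)-2-(benzyloxy)-6-methylbenzoic acid F8. Steglich coupling with 12 (DCC, DMAP, CH2Cl2) would give benzyl 4-{[4-(allyloxy)-2-(benzyloxy)-6-methylbenzoyl]oxy}-2-methoxy-6-methylbenzoate F9. Deallylation (Pd(PPh3)4, 4-MeC6H4SO2Na) would give benzyl 4-{[2-(benzyloxy)-4-hydroxy-6-methylbenzoyl]oxy}-2-methoxy-6-methylbenzoate F10. Acylation of F10 with 16 would give 21.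

Further compounds

F1 | step 4 | benzyl 2-hydroxy-6-methoxy-4-[(triisopropylsilyl)oxy]benzoate | COc1cc(O[Si](C(C)C)(C(C)C)C(C)C)cc(O)c1C(=O)OCc1ccccc1
F2 | step 4 | benzyl 2-methoxy-4-[(triisopropylsilyl)oxy]-6-{[(trifluoromethyl)sulfonyl]oxy}benzoate | COc1cc(O[Si](C(C)C)(C(C)C)C(C)C)cc(OS(=O)(=O)C(F)(F)F)c1C(=O)OCc1ccccc1
F3 | step 2 | 1-methoxy-3-(methoxymethoxy)-5-[(triisopropylsilyl)oxy]benzene | COCOc1cc(OC)cc(O[Si](C(C)C)(C(C)C)C(C)C)c1
F4 | step 2 | 2-iodo-1-methoxy-3-(methoxymethoxy)-5-[(triisopropylsilyl)oxy]benzene | COCOc1cc(O[Si](C(C)C)(C(C)C)C(C)C)cc(OC)c1I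
F5 | step 10 | 4-(allyloxy)-2-hydroxy-6-methylbenzaldehyde | Cc1cc(OCC=C)cc(O)c1C=O
F6 | step 10 | 4-(allyloxy)-2-(benzyloxy)-6-methylbenzaldehyde | Cc1cc(OCC=C)cc(OCc2ccccc2)c1C=O
F7 | step 10 | 2-(benzyloxy)-4-hydroxy-6-methylbenzaldehyde | Cc1cc(O)cc(OCc2ccccc2)c1C=O
F8 | step 12 | 4-(allyloxy)-2-(benzyloxy)-6-methylbenzoic acid | Cc1cc(OCC=C)cc(OCc2ccccc2)c1C(=O)O
F9 | step 12 | benzyl 4-{[4-(allyloxy)-2-(benzyloxy)-6-methylbenzoyl]oxy}-2-methoxy-6-methylbenzoate | COc1cc(OC(=O)c2c(C)cc(OCC=C)cc2OCc2ccccc2)cc(C)c1C(=O)OCc1ccccc1
F10 | step 12 | benzyl 4-{[2-(benzyloxy)-4-hydroxy-6-methylbenzoyl]oxy}-2-methoxy-6-methylbenzoate | COc1cc(OC(=O)c2c(C)cc(O)cc2OCc2ccccc2)cc(C)c1C(=O)OCc1ccccc1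
A1 | alternative 1 | 1,1-dimethoxy-3-(trimethylsilyloxy)buta-1,3-diene | COC(OC)=CC(=C)O[Si](C)(C)C
A2 | alternative 1 | benzyl but-2-ynoate | CC#CC(=O)OCc1ccccc1
A3 | alternative 1 | benzyl 4-hydroxy-2-methoxy-6-methylbenzoate | COc1cc(O)cc(C)c1C(=O)OCc1ccccc1
A4 | alternative 2 | benzyl 4-{[(2E)-5-diazo-3-methyl-4-oxopent-2-enoyl]oxy}-2-methoxy-6-methylbenzoate | COc1cc(OC(=O)/C=C(\C)C(=O)C=[N+]=[N-])cc(C)c1C(=O)OCc1ccccc1
A5 | alternative 2 | (triisopropylsilyloxy)acetylene | C#CO[Si](C(C)C)(C(C)C)C(C)C
A6 | alternative 2 | benzyl 4-{[2-hydroxy-6-methyl-4-(triisopropylsilyloxy)benzoyl]oxy}-2-methoxy-6-methylbenzoate | COc1cc(OC(=O)c2c(C)cc(O[Si](C(C)C)(C(C)C)C(C)C)cc2O)cc(C)c1C(=O)OCc1ccccc1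
A7 | alternative 3 | benzyl 4-{[1,3-bis(trimethylsilyloxy)buta-1,3-dien-1-yl]oxy}-2-methoxy-6-methylbenzoate | COc1cc(OC(O[Si](C)(C)C)=CC(=C)O[Si](C)(C)C)cc(C)c1C(=O)OCc1ccccc1
A8 | alternative 3 | 4,4-bis(allyloxy)but-3-en-2-one | CC(=O)C=C(OCC=C)OCC=C
A9 | alternative 3 | benzyl 4-{[4-(allyloxy)-2-hydroxy-6-methylbenzoyl]oxy}-2-methoxy-6-methylbenzoate | COc1cc(OC(=O)c2c(C)cc(OCC=C)cc2O)cc(C)c1C(=O)OCc1ccccc1
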